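Cutting the ten-membered ring at C2–C3 is the disconnection on which everything rests: the C1=C10 alkene and the C4–C5 unit are 1,5-related across this bond, and the contiguous C6–C9 stereocentres fit a carvone-derived cyclohexane (C5–C10). One operation, the anionic oxy-Cope rearrangement of a 1-(2-propenyl)-2-vinylcyclohexanol, forms C2–C3, cleaves C5–C10 and delivers the C4–C5 enolate, trapped as its triflate. The precursor carries both alkenyl groups equatorial (vinyl on the face of the C7 isopropenyl group, set by a semipinacol shift), so the ring-trans C4=C5 needed for the epoxide results. The ring-cis 1(10) geometry is fixed later, when SeO2 oxidises C14 to the future ester carbon.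

Key step: step 13

Remark: the target is taken exactly as its SMILES encodes it (4R,5R,6S,7S,8R,9R: O6, C11 and O8 on one ring face, O9 on the other). Germacrane numbering is used throughout; "up" means the ring face that carries the C7 isopropenyl group and "down" the other face.

Step 1
Reactants: 1 (S)-(+)-carvone
Product: 2 carvone oxide, (1S,4S,6S)-1-methyl-4-(prop-1-en-2-yl)-7-oxabicyclo[4.1.0]heptan-2-one (C9–C10 epoxide down)
Conditions: 30% H2O2, NaOH (aq.), MeOH, 0 °C
Reagents that add atoms: hydrogen peroxide, OO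
Why: Weitz–Scheffer nucleophilic epoxidation touches only the enone, and hydroperoxide should add to C9 on the face away from the isopropenyl group, which sets C9 and C10 (epoxide down).

Step 2
Reactants: 2 carvone oxide; 3 vinylmagnesium bromide
Product: 4 epoxy alcohol, (1S,2S,4S,6S)-1-methyl-4-(prop-1-en-2-yl)-2-vinyl-7-oxabicyclo[4.1.0]heptan-2-ol (5-OH down and cis to the epoxide oxygen, vinyl up)
Conditions: THF, −78 °C; aq. NH4Cl
Reagents that add atoms: none
Why: Grignard 1,2-addition to the α,β-epoxy ketone should take the carbonyl face opposite the epoxide oxygen, which sets C5 with the vinyl group anti-periplanar to the C10–O bond.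

Step 3
Reactants: 4 epoxy alcohol
Product: 5 hydroxy ketone, (2R,3S,5S)-3-hydroxy-2-methyl-5-(prop-1-en-2-yl)-2-vinylcyclohexan-1-one (C10 vinyl up and methyl down, 9-OH down)
Conditions: ZnBr2 (0.3 equiv), CH2Cl2, 0 °C to rt
Reagents that add atoms: none
Why: Semipinacol rearrangement of a tertiary α-hydroxy epoxide: the Lewis acid opens the epoxide at tertiary C10 and the anti-periplanar vinyl group shifts from C5 to C10 with inversion, so C10 is set with vinyl up while the C9 hydroxyl stays down.

Step 4
Reactants: 5 hydroxy ketone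
Product: 6 β,γ-enone, (2R,5R)-2-methyl-5-(prop-1-en-2-yl)-2-vinylcyclohex-3-en-1-one
Conditions: Burgess reagent (MeO2CN–SO2NEt3 inner salt), PhMe, 60 °C
Reagents that add atoms: none
Why: Burgess dehydration (syn elimination of the sulfamate) can only remove a C8 hydrogen because C10 is quaternary, so the C8=C9 alkene forms without touching C7 or C10.

Step 5
Reactants: 6 β,γ-enone
Product: 7 allylic chloride, (2R,5R)-5-(3-chloroprop-1-en-2-yl)-2-methyl-2-vinylcyclohex-3-en-1-one
Conditions: Ca(OCl)2, CO2 (solid), CH2Cl2–H2O, 0 °C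
Reagents that add atoms: calcium hypochlorite, [Ca+2].[O-]Cl.[O-]Cl
Why: Ene-type chlorination by HOCl should select the electron-rich 1,1-disubstituted isopropenyl group and turn it into a 2-(chloromethyl)vinyl group that is deactivated toward peracid; no stereocentre is affected.

Step 6
Reactants: 7 allylic chloride
Product: 8 epoxy ketone, the C8–C9 epoxide of 7 (epoxide oxygen down)
Conditions: mCPBA (1.1 equiv), NaHCO3, CH2Cl2, 0 °C
Reagents that add atoms: 3-chloroperoxybenzoic acid, OOC(=O)c1cccc(Cl)c1
Why: Prilezhaev epoxidation should take the ring alkene, the only alkene that is neither monosubstituted nor deactivated by an allylic chlorine, on the face anti to the adjacent C7 substituent, which sets C8 and C9.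

Step 7
Reactants: 8 epoxy ketone
Product: 9 hydroxy ether, 8-(4-methoxybenzyloxy) up and 9-hydroxy down, chloride retained
Conditions: 4-methoxybenzyl alcohol (5 equiv), Yb(OTf)3 (10 mol %), CH2Cl2, rt
Reagents that add atoms: 4-methoxybenzyl alcohol, COc1ccc(CO)cc1
Why: Lewis acid-catalysed epoxide alcoholysis by trans-diaxial opening (Fürst–Plattner rule) at C8, the carbon remote from the quaternary centre and from the electron-withdrawing ketone, inverts C8 (ether up) and leaves the C9 hydroxyl down, so O8 and O9 are differentiated at once.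

Step 8
Reactants: 9 hydroxy ether
Product: 10 hydroxy ketone with the isopropenyl group restored (8-OPMB up, 9-OH down)
Conditions: Bu3SnH, AIBN (cat.), PhH, 80 °C
Reagents that add atoms: none
Why: Radical-chain dehalogenation of the allylic chloride passes through a 2-substituted allyl radical with equivalent termini, so hydrogen transfer can only regenerate the isopropenyl group.

Step 9
Reactants: 10 hydroxy ketone
Product: 11 silyl ether, 9-OTBS down
Conditions: TBSOTf, 2,6-lutidine, CH2Cl2, −78 to 0 °C
Reagents that add atoms: tert-butyldimethylsilyl triflate, CC(C)(C)[Si](C)(C)OS(=O)(=O)C(F)(F)F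
Why: Silylation of the hindered C9 alcohol with a silyl triflate protects the β-hydroxy ketone against retro-aldol cleavage in the enolate steps.

Step 10
Reactants: 11 silyl ether
Product: 13 α-hydroxy ketone with 6-OH down, via potassium enolate 12 (not isolated)
Conditions: KHMDS, THF, −78 °C; 2-(phenylsulfonyl)-3-phenyloxaziridine, −78 °C; aq. NH4Cl
Reagents that add atoms: 2-(phenylsulfonyl)-3-phenyloxaziridine, O=S(=O)(c1ccccc1)N1OC1c1ccccc1
Why: Enolate hydroxylation with an N-sulfonyloxaziridine: the ketone can enolise only toward C6 and oxygen should enter anti to the adjacent C7 isopropenyl group, a C6 configuration that step 11 corrects.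

Step 11
Reactants: 13 α-hydroxy ketone
Product: 15 ketone with 6-(3,4-dimethoxybenzyloxy) up, via 6-epimeric ether 14 (not isolated)
Conditions: 3,4-dimethoxybenzyl trichloroacetimidate, TfOH (1 mol %), CH2Cl2, 0 °C; then DBU, PhMe, 60 °C
Reagents that add atoms: 3,4-dimethoxybenzyl 2,2,2-trichloroacetimidate, COc1ccc(COC(=N)C(Cl)(Cl)Cl)cc1OC
Why: Acid-catalysed imidate benzylation, then base-mediated epimerisation of the α-alkoxy ketone: in the chair that keeps the C8 and C9 ethers equatorial the down 6-ether is axial and 1,3-diaxial to the C10 methyl, so equilibration through the enolate should give the equatorial (up) 6-ether.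

Step 12
Reactants: 15 ketone; 16 2-propenylmagnesium bromide
Product: 17 trans-1-(2-propenyl)-2-vinylcyclohexanol: C5 OH up and 2-propenyl down, 6-ODMB up, C7 isopropenyl, 8-OPMB up, 9-OTBS down, C10 vinyl up and methyl down
Conditions: CeCl3 (anhydrous), THF, −78 to 0 °C; aq. NH4Cl
Reagents that add atoms: none
Why: Organocerium 1,2-addition to the hindered, enolisable ketone: the axial trajectory is blocked by the axial C7 isopropenyl group, so the nucleophile should enter equatorially, which sets C5 with an axial hydroxyl and a 2-propenyl group trans to the C10 vinyl group (both equatorial).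

Step 13
Reactants: 17 trans-1-(2-propenyl)-2-vinylcyclohexanol
Product: 20 cyclodecadienyl triflate (C4=C5–OTf and C1=C10 both ring-trans; 6-ODMB, 8-OPMB, 9-OTBS, C7 isopropenyl), via potassium alkoxide 18 (not isolated), via potassium enolate 19 (not isolated)
Conditions: KH, 18-crown-6, THF, 0 °C to rt; then PhNTf2, −78 to 0 °C; aq. NH4Cl
Reagents that add atoms: N-phenylbis(trifluoromethanesulfonimide), FC(F)(F)S(=O)(=O)N(c1ccccc1)S(=O)(=O)C(F)(F)F
Why: Deprotonation gives the crown-separated C5 alkoxide 18, whose anionic oxy-Cope ([3,3]-sigmatropic) rearrangement forms C2–C3 as C5–C10 breaks, and the C4–C5 enolate 19 so released is O-sulfonylated by PhNTf2 before it can equilibrate. The closest known reaction type is the anionic oxy-Cope ring expansion of 1,2-dialkenylcyclohexanols to cyclodec-5-enones with trapping of the enolate. The ten-membered ring is not closed by a cyclisation but opened out of the cyclohexane, a four-atom ring expansion through a chair six-centre transition state. No stereocentre is created: C5 and C10 become sp2 and C6–C9 are untouched. The selectivity needed is the ring-trans C4=C5 enolate, which requires an equatorial C10 vinyl group, and the substrate secures it because the only chair that keeps the three ring ethers equatorial also holds both alkenyl groups equatorial. That chair leads to the ring-trans, ring-trans diene, so the 1(10) alkene emerges ring-trans and is turned ring-cis in step 17.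

Step 14
Reactants: 20 cyclodecadienyl triflate
Product: 21 triene with C4=C5–H (ring-trans) and C1=C10 (ring-trans)
Conditions: Pd(OAc)2 (5 mol %), PPh3, HCO2H, Bu3N, DMF, 50 °C
Reagents that add atoms: none
Why: Palladium-catalysed formate reduction of the enol triflate (oxidative addition, formate exchange, decarboxylation, C–H reductive elimination) replaces OTf by H with retention of alkene geometry.

Step 15
Reactants: 21 triene
Product: 22 allylic alcohol with free 6-OH
Conditions: DDQ (1.1 equiv), CH2Cl2–pH 7 buffer, 0 °C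
Reagents that add atoms: none
Why: Oxidative debenzylation: DDQ should oxidise the 3,4-dimethoxybenzyl ether faster than the 4-methoxybenzyl ether at C8, so only the C6 hydroxyl is freed.

Step 16
Reactants: 22 allylic alcohol
Product: 23 epoxy alcohol, (4R,5R)-4,5-epoxide
Conditions: VO(acac)2 (5 mol %), t-BuOOH, CH2Cl2, 0 °C
Reagents that add atoms: tert-butyl hydroperoxide, CC(C)(C)OO
Why: Hydroxyl-directed epoxidation of an allylic alcohol: only C4=C5 has a free allylic hydroxyl, and with H-6 eclipsing the alkene (1,3-allylic strain against C15) the C6 oxygen delivers the peroxide to the outer face, which should set C4 and C5 as 4R,5R.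

Step 17
Reactants: 23 epoxy alcohol
Product: 24 triol with 12-OH and 14-OH, 1(10) alkene now ring-cis
Conditions: SeO2 (0.5 equiv), t-BuOOH, CH2Cl2, rt
Reagents that add atoms: tert-butyl hydroperoxide, CC(C)(C)OO (oxygen relayed by SeO2)
Why: Riley allylic oxidation (ene reaction, then [2,3]-sigmatropic shift) of the allylic methyl groups C12 and C14; the [2,3] step places the new C14 oxygen trans to C2, which should turn the 1(10) alkene ring-cis, as is known for 4,5-epoxygermacra-1(10)-enes.

Step 18
Reactants: 24 triol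
Product: 26 α-methylene lactone enal, via lactol 25 (not isolated)
Conditions: TEMPO (20 mol %), PhI(OAc)2, CH2Cl2, rt
Reagents that add atoms: none
Why: Oxoammonium oxidation of the two primary allylic alcohols: the C12 aldehyde is captured by the cis C6 hydroxyl as a five-membered lactol that is oxidised on to the lactone (oxidative lactonisation), while C14 stops at the enal.

Step 19
Reactants: 26 α-methylene lactone enal
Product: 27 lactone acid (C14 carboxylic acid)
Conditions: NaClO2, NaH2PO4, 2-methyl-2-butene, t-BuOH–H2O, 0 °C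
Reagents that add atoms: sodium chlorite, [Na+].[O-]Cl=O
Why: Pinnick oxidation converts the enal into the acid under buffered conditions that should leave epoxide, lactone and ethers alone.

Step 20
Reactants: 27 lactone acid
Product: 28 methyl ester
Conditions: MeI, KHCO3, DMF, rt
Reagents that add atoms: iodomethane, CI
Why: Carboxylate O-alkylation (SN2) gives the methyl ester without a diazoalkane, which would add to the α-methylene lactone.

Step 21
Reactants: 28 methyl ester
Product: 29 alcohol with free 8-OH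
Conditions: DDQ, CH2Cl2–pH 7 buffer, rt
Reagents that add atoms: none
Why: Oxidative cleavage of the 4-methoxybenzyl ether frees the C8 hydroxyl under neutral conditions compatible with the epoxide and both conjugated carbonyl groups.

Step 22
Reactants: 29 alcohol
Product: 30 8-methacrylate (9-OTBS retained)
Conditions: methacryloyl chloride, Et3N, DMAP (cat.), CH2Cl2, 0 °C
Reagents that add atoms: methacryloyl chloride, C=C(C)C(=O)Cl
Why: DMAP-catalysed acylation of the hindered C8 alcohol is done while O9 is still silylated, so no acyl migration is possible.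

Step 23
Reactants: 30 8-methacrylate
Product: 31 alcohol with free 9-OH
Conditions: HF·pyridine, pyridine, THF, 0 °C to rt
Reagents that add atoms: none
Why: Pyridine-buffered fluoride desilylation should free the C9 alcohol without opening the epoxide or adding to the Michael acceptors.

Step 24
Reactants: 31 alcohol
Product: 32 target
Conditions: Ac2O, pyridine, DMAP (cat.), CH2Cl2, 0 °C
Reagents that add atoms: acetic anhydride, CC(=O)OC(C)=O
Why: DMAP-catalysed acetylation should be fast enough to outrun O8-to-O9 acyl migration and completes the target.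

Compound list
1 | (S)-(+)-carvone | CC1=CC[C@@H](CC1=O)C(=C)C | starting material
2 | carvone oxide (epoxide down) | O=C1C[C@@H](C(C)=C)C[C@@H]2O[C@]12C | intermediate
3 | vinylmagnesium bromide | C=C[Mg]Br | starting material
4 | epoxy alcohol (5-OH down, vinyl up) | O[C@]1(C=C)C[C@@H](C(C)=C)C[C@@H]2O[C@]12C | intermediate
5 | hydroxy ketone (C10 vinyl up, 9-OH down) | O=C1C[C@@H](C(C)=C)C[C@H](O)[C@@]1(C)C=C | intermediate
6 | β,γ-enone | O=C1C[C@@H](C(C)=C)C=C[C@@]1(C)C=C | intermediate
7 | allylic chloride | O=C1C[C@@H](C(CCl)=C)C=C[C@@]1(C)C=C | intermediate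
8 | epoxy ketone (C8–C9 epoxide down) | O=C1C[C@@H](C(CCl)=C)[C@@H]2O[C@@H]2[C@@]1(C)C=C | intermediate
9 | hydroxy ether (8-OPMB up, 9-OH down, chloride) | O=C1C[C@@H](C(CCl)=C)[C@@H](OCc3ccc(OC)cc3)[C@H](O)[C@@]1(C)C=C | intermediate
10 | hydroxy ketone (isopropenyl restored) | O=C1C[C@@H](C(C)=C)[C@@H](OCc3ccc(OC)cc3)[C@H](O)[C@@]1(C)C=C | intermediate
11 | silyl ether (9-OTBS down) | O=C1C[C@@H](C(C)=C)[C@@H](OCc3ccc(OC)cc3)[C@H](O[Si](C)(C)C(C)(C)C)[C@@]1(C)C=C | intermediate
12 | potassium enolate of 11 | [K+].[O-]C1=C[C@@H](C(C)=C)[C@@H](OCc3ccc(OC)cc3)[C@H](O[Si](C)(C)C(C)(C)C)[C@@]1(C)C=C | intermediate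
13 | α-hydroxy ketone (6-OH down) | O=C1[C@H](O)[C@@H](C(C)=C)[C@@H](OCc3ccc(OC)cc3)[C@H](O[Si](C)(C)C(C)(C)C)[C@@]1(C)C=C | intermediate
14 | 6-epimeric ether (6-ODMB down) | O=C1[C@H](OCc3ccc(OC)c(OC)c3)[C@@H](C(C)=C)[C@@H](OCc3ccc(OC)cc3)[C@H](O[Si](C)(C)C(C)(C)C)[C@@]1(C)C=C | intermediate
15 | ketone (6-ODMB up) | O=C1[C@@H](OCc3ccc(OC)c(OC)c3)[C@@H](C(C)=C)[C@@H](OCc3ccc(OC)cc3)[C@H](O[Si](C)(C)C(C)(C)C)[C@@]1(C)C=C | intermediate
16 | 2-propenylmagnesium bromide | C=C(C)[Mg]Br | starting material
17 | trans-1-(2-propenyl)-2-vinylcyclohexanol (key-step precursor) | O[C@@]1(C(C)=C)[C@@H](OCc3ccc(OC)c(OC)c3)[C@@H](C(C)=C)[C@@H](OCc3ccc(OC)cc3)[C@H](O[Si](C)(C)C(C)(C)C)[C@@]1(C)C=C | intermediate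
18 | potassium alkoxide of 17 | [K+].[O-][C@@]1(C(C)=C)[C@@H](OCc3ccc(OC)c(OC)c3)[C@@H](C(C)=C)[C@@H](OCc3ccc(OC)cc3)[C@H](O[Si](C)(C)C(C)(C)C)[C@@]1(C)C=C | intermediate
19 | potassium enolate (ten-membered ring) | [K+].C/C1=C(/[O-])[C@@H](OCc3ccc(OC)c(OC)c3)[C@@H](C(C)=C)[C@@H](OCc3ccc(OC)cc3)[C@H](O[Si](C)(C)C(C)(C)C)/C(C)=C/CC1 | intermediate
20 | cyclodecadienyl triflate (key-step product) | C/C1=C(/OS(=O)(=O)C(F)(F)F)[C@@H](OCc3ccc(OC)c(OC)c3)[C@@H](C(C)=C)[C@@H](OCc3ccc(OC)cc3)[C@H](O[Si](C)(C)C(C)(C)C)/C(C)=C/CC1 | intermediate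
21 | triene | C/C1=C\[C@@H](OCc3ccc(OC)c(OC)c3)[C@@H](C(C)=C)[C@@H](OCc3ccc(OC)cc3)[C@H](O[Si](C)(C)C(C)(C)C)/C(C)=C/CC1 | intermediate
22 | allylic alcohol (6-OH) | C/C1=C\[C@@H](O)[C@@H](C(C)=C)[C@@H](OCc3ccc(OC)cc3)[C@H](O[Si](C)(C)C(C)(C)C)/C(C)=C/CC1 | intermediate
23 | epoxy alcohol (4R,5R) | C[C@@]12O[C@@H]2[C@@H](O)[C@@H](C(C)=C)[C@@H](OCc3ccc(OC)cc3)[C@H](O[Si](C)(C)C(C)(C)C)/C(C)=C/CC1 | intermediate
24 | triol (12-OH, 14-OH; 1(10) ring-cis) | C[C@@]12O[C@@H]2[C@@H](O)[C@@H](C(CO)=C)[C@@H](OCc3ccc(OC)cc3)[C@H](O[Si](C)(C)C(C)(C)C)/C(CO)=C\CC1 | intermediate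
25 | lactol enal | C[C@@]12O[C@@H]2[C@H]3OC(O)C(=C)[C@H]3[C@@H](OCc4ccc(OC)cc4)[C@H](O[Si](C)(C)C(C)(C)C)/C(C=O)=C\CC1 | intermediate
26 | α-methylene lactone enal | C[C@@]12O[C@@H]2[C@H]3OC(=O)C(=C)[C@H]3[C@@H](OCc4ccc(OC)cc4)[C@H](O[Si](C)(C)C(C)(C)C)/C(C=O)=C\CC1 | intermediate
27 | lactone acid | C[C@@]12O[C@@H]2[C@H]3OC(=O)C(=C)[C@H]3[C@@H](OCc4ccc(OC)cc4)[C@H](O[Si](C)(C)C(C)(C)C)/C(C(=O)O)=C\CC1 | intermediate
28 | methyl ester | C[C@@]12O[C@@H]2[C@H]3OC(=O)C(=C)[C@H]3[C@@H](OCc4ccc(OC)cc4)[C@H](O[Si](C)(C)C(C)(C)C)/C(C(=O)OC)=C\CC1 | intermediate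
29 | 8-alcohol | C[C@@]12O[C@@H]2[C@H]3OC(=O)C(=C)[C@H]3[C@@H](O)[C@H](O[Si](C)(C)C(C)(C)C)/C(C(=O)OC)=C\CC1 | intermediate
30 | 8-methacrylate | C[C@@]12O[C@@H]2[C@H]3OC(=O)C(=C)[C@H]3[C@@H](OC(=O)C(C)=C)[C@H](O[Si](C)(C)C(C)(C)C)/C(C(=O)OC)=C\CC1 | intermediate
31 | 9-alcohol | C[C@@]12O[C@@H]2[C@H]3OC(=O)C(=C)[C@H]3[C@@H](OC(=O)C(C)=C)[C@H](O)/C(C(=O)OC)=C\CC1 | intermediate
32 | target | C=C(C)C(=O)O[C@@H]1[C@@H]2C(=C)C(=O)O[C@@H]2[C@H]2O[C@]2(C)CC/C=C(/C(=O)OC)[C@H]1OC(C)=O | target

Total step count: 24. Longest linear sequence: 24 steps from (S)-(+)-carvone.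

Steps most likely to fail

1. Step 13 (key step). The enolate may move by proton transfer to the C5–C6 side, or be O-sulfonylated too slowly as a crown-complexed potassium salt, so that the C4=C5 triflate is not formed cleanly. The fallback sets out from 17 and comes back at 20: the same KH/18-crown-6 rearrangement is quenched at −78 °C with TMSCl/Et3N to isolate the trimethylsilyl enol ether F1. MeLi in THF at 0 °C then regenerates the lithium enolate regiospecifically, and N-(5-chloro-2-pyridyl)bis(trifluoromethanesulfonimide) converts it into 20.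

2. Step 17. Selenous acid may open the acid-sensitive 4,5-epoxide, or the double oxidation may stall at the less reactive isopropenyl methyl. The fallback sets out from 20 and comes back at 26, with the Riley oxidation moved ahead of the epoxide:
- SeO2/t-BuOOH on 20, whose electron-poor enol triflate alkene is inert to the ene reaction, should give the 12,14-diol triflate F2 with the 1(10) alkene already ring-cis.
- Pd(OAc)2/PPh3/HCO2H/Bu3N removes the triflate to give diol triene F3.
- DDQ frees O6 to give triol F4.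
- TEMPO/PhI(OAc)2 closes the lactone and oxidises C14 to give lactone enal F5.
- mCPBA/NaHCO3 then epoxidises C4=C5, the only electron-rich alkene left, on its outer face to give 26.

3. Step 12. The congested, enolisable ketone may be deprotonated instead of attacked, returning 15. The fallback sets out from 15 and comes back at 17: the slimmer ethynylmagnesium bromide with CeCl3 adds along the same equatorial trajectory to give the propargylic alcohol F6. Alkoxide-directed, CuI-catalysed carbomagnesiation with MeMgBr in THF then places methyl on the alkyne carbon next to the carbinol, and protonation gives 17.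

Further compounds
F1 | step 13 | trimethylsilyl enol ether of the ring-expanded ketone | C/C1=C(/O[Si](C)(C)C)[C@@H](OCc3ccc(OC)c(OC)c3)[C@@H](C(C)=C)[C@@H](OCc3ccc(OC)cc3)[C@H](O[Si](C)(C)C(C)(C)C)/C(C)=C/CC1
F2 | step 17 | 12,14-diol triflate (1(10) ring-cis) | C/C1=C(/OS(=O)(=O)C(F)(F)F)[C@@H](OCc3ccc(OC)c(OC)c3)[C@@H](C(CO)=C)[C@@H](OCc3ccc(OC)cc3)[C@H](O[Si](C)(C)C(C)(C)C)/C(CO)=C\CC1
F3 | step 17 | 12,14-diol triene | C/C1=C\[C@@H](OCc3ccc(OC)c(OC)c3)[C@@H](C(CO)=C)[C@@H](OCc3ccc(OC)cc3)[C@H](O[Si](C)(C)C(C)(C)C)/C(CO)=C\CC1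
F4 | step 17 | 6,12,14-triol triene | C/C1=C\[C@@H](O)[C@@H](C(CO)=C)[C@@H](OCc3ccc(OC)cc3)[C@H](O[Si](C)(C)C(C)(C)C)/C(CO)=C\CC1
F5 | step 17 | α-methylene lactone enal with C4=C5 alkene | C/C1=C\[C@H]3OC(=O)C(=C)[C@H]3[C@@H](OCc4ccc(OC)cc4)[C@H](O[Si](C)(C)C(C)(C)C)/C(C=O)=C\CC1
F6 | step 12 | 5-ethynyl carbinol (5-OH up) | O[C@@]1(C#C)[C@@H](OCc3ccc(OC)c(OC)c3)[C@@H](C(C)=C)[C@@H](OCc3ccc(OC)cc3)[C@H](O[Si](C)(C)C(C)(C)C)[C@@]1(C)C=C
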